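**Plan**

- Numbering (elemane skeleton): C10 is the quaternary ring carbon (methyl C14, vinyl C1=C2); C9 is the ring CH2; C8 carries the acyloxy group; C7 and C6 are the lactone ring-fusion carbons (O on C6); C5 carries C4(=C3H2)–C15H2OH; the lactone is O–C12(=O)–C11(=C13H2)–C7.
- Retrosynthesis: remove the C8 ester (inversion at C8), then cut the cyclohexane at C9–C10 and C6–C7 in one operation. This gives lactol 14 (C1, C2, C10, C14, C5, C6, C3, C4, C15) and methyl 2-methylidene-4-oxopentanoate 18 (C7–C9, C11–C13).
- Enabling feature: C8, the oxygenated ring carbon, lies between C7 and C9, so a ketone at C8 can act as a carbon nucleophile on both sides. C5 lies between C6 (latent aldehyde, its oxygen becomes the lactone oxygen) and C10 (tertiary end of a Z-allyl cation C10–C1–C2 whose other end becomes the vinyl group). Ring C5–C6–C7–C8–C9–C10 therefore arises by a (3+3) union, and O6 then closes the five-membered lactone on C12.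
- Forward order: the lactol and the keto ester are made separately; step 12 forms C6–C7, then C9–C10, then the lactone; C8 is then reduced, esterified with inversion, and the silyl ethers are removed.
- Stereochemistry: C5 from a rhodium/(R)-BINAP conjugate addition; C6 and C7 from a chelated syn-aldol addition; C10 from a chair ring closure under 1,3-allylic strain of the Z-alkene (set by trans-hydroalumination); C8 from equatorial hydride attack followed by Mitsunobu inversion; the acyl stereocentre from methyl (2R)-3-hydroxy-2-methylpropanoate.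

Key step: step 12

Assumption: the facial sense of BINAP–rhodium additions to (E)-enoates is taken to be the usual one, so that the (R)-ligand delivers the alkenyl group to the α-re face and gives (3S)-9.

Step 1
Reactants: 1 but-2-yn-1-ol
Product: 3 (2Z)-3-iodobut-2-en-1-ol, via cyclic sodium alkenylalanate 2 (not isolated)
Conditions: NaAlH2(OCH2CH2OCH3)2, THF, 0 °C to rt; then I2, −78 °C to rt
Reagents that add atoms: iodine [I][I]
Why: Alkoxide-directed trans-hydroalumination puts aluminium on C3 cis to the CH2O group, and iodination of the carbon–aluminium bond with retention should give the Z-iodide that fixes the alkene geometry needed in step 12 (hydroalumination–iodination).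

Step 2
Reactants: 3 (2Z)-3-iodobut-2-en-1-ol
Product: 4 (2Z)-3-iodo-1-methoxybut-2-ene
Conditions: NaH, CH3I, THF, 0 °C to rt
Reagents that add atoms: iodomethane IC
Why: Williamson etherification of the primary allylic alkoxide gives a methyl ether that is inert until it serves as the allylic leaving group in step 12.

Step 3
Reactants: 4 (2Z)-3-iodo-1-methoxybut-2-ene
Product: 7 [(2E)-4-methoxybut-2-en-2-yl]boronic acid, via alkenyllithium 5 (not isolated), via lithium alkenyl(triisopropoxy)borate 6 (not isolated)
Conditions: t-BuLi (2 equiv), Et2O, −78 °C; then B(Oi-Pr)3, −78 °C to rt; then 1 M HCl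
Reagents that add atoms: triisopropyl borate CC(C)OB(OC(C)C)OC(C)C; water O
Why: Iodine–lithium exchange with retention of the alkene geometry, trapping by the borate ester and hydrolysis should give the alkenylboronic acid (borylation of an alkenyllithium; the descriptor changes to E only because boron ranks below carbon).

Step 4
Reactants: 7 [(2E)-4-methoxybut-2-en-2-yl]boronic acid; 8 methyl (2E)-4,4-dimethoxybut-2-enoate
Product: 9 methyl (3S,4Z)-3-(dimethoxymethyl)-6-methoxy-4-methylhex-4-enoate
Conditions: [Rh(OH)(cod)]2 (3 mol %), (R)-BINAP, 1,4-dioxane/H2O (10:1), 50 °C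
Reagents that add atoms: none
Why: Asymmetric 1,4-addition of the alkenylboronic acid to the β-substituted acrylate catalysed by monovalent rhodium (Hayashi–Miyaura reaction) should set C5 by delivery of the alkenyl group from the (R)-BINAP complex to one face of the (E)-enoate, with the alkene geometry retained in the transmetalation.

Step 5
Reactants: 9 methyl (3S,4Z)-3-(dimethoxymethyl)-6-methoxy-4-methylhex-4-enoate
Product: 12 methyl (3R,4Z)-3-(dimethoxymethyl)-6-methoxy-4-methyl-2-methylidenehex-4-enoate, via Mannich base 10 (not isolated), via trimethylammonium iodide 11 (not isolated)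
Conditions: LiN(i-Pr)2, THF, −78 °C; then dimethyl(methylidene)ammonium iodide, −78 to 0 °C; then CH3I, MeOH, rt; then NaHCO3 (aq.), CH2Cl2, rt
Reagents that add atoms: dimethyl(methylidene)ammonium iodide C=[N+](C)C.[I-]
Why: Mannich reaction of the ester enolate, N-methylation and β-elimination of trimethylamine install the C3 methylidene group (α-methylenation of an ester), while C5 is not deprotonated and keeps its configuration (the descriptor changes only through the priority rules).

Step 6
Reactants: 12 methyl (3R,4Z)-3-(dimethoxymethyl)-6-methoxy-4-methyl-2-methylidenehex-4-enoate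
Product: 13 (3R,4Z)-3-(dimethoxymethyl)-6-methoxy-4-methyl-2-methylidenehex-4-en-1-ol
Conditions: i-Bu2AlH (2.5 equiv), CH2Cl2, −78 °C; aq. potassium sodium tartrate
Reagents that add atoms: none
Why: 1,2-Reduction of the conjugated ester by the aluminium hydride should give the primary allylic alcohol (C15–OH) and leave the acetal untouched (ester reduction).

Step 7
Reactants: 13 (3R,4Z)-3-(dimethoxymethyl)-6-methoxy-4-methyl-2-methylidenehex-4-en-1-ol
Product: 14 (3R)-3-[(2Z)-4-methoxybut-2-en-2-yl]-4-methylideneoxolan-2-ol (mixture of anomers)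
Conditions: PPTS, acetone/H2O (4:1), rt
Reagents that add atoms: water O
Why: Acid-catalysed acetal hydrolysis with capture of the aldehyde by the C15 hydroxyl should give the five-membered lactol, which masks the C6 aldehyde and protects the doubly allylic stereocentre C5 from epimerisation (acetal hydrolysis and hemiacetal formation).

Step 8
Reactants: 15 trimethyl phosphonoacetate; 16 chloroacetone
Product: 17 methyl 2-(dimethoxyphosphoryl)-4-oxopentanoate
Conditions: NaH, THF, 0 °C; then 16, NaI (cat.), rt
Reagents that add atoms: none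
Why: C-alkylation of the sodium phosphonoacetate anion by the α-chloroketone should give the keto phosphonate (enolate alkylation).

Step 9
Reactants: 17 methyl 2-(dimethoxyphosphoryl)-4-oxopentanoate
Product: 18 methyl 2-methylidene-4-oxopentanoate
Conditions: HCHO (37 % aq.), K2CO3, THF/H2O, rt
Reagents that add atoms: formaldehyde C=O
Why: Horner–Wadsworth–Emmons olefination of formaldehyde should give the α-methylene ester that carries C7–C9 and C11–C13.

Step 10
Reactants: 19 methyl (2R)-3-hydroxy-2-methylpropanoate
Product: 20 methyl (2R)-3-[(tert-butyldimethylsilyl)oxy]-2-methylpropanoate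
Conditions: TBSCl, imidazole, CH2Cl2, rt
Reagents that add atoms: tert-butyldimethylsilyl chloride CC(C)(C)[Si](C)(C)Cl
Why: Silylation of the primary alcohol should proceed without touching the stereocentre (silyl ether formation).

Step 11
Reactants: 20 methyl (2R)-3-[(tert-butyldimethylsilyl)oxy]-2-methylpropanoate
Product: 21 (2R)-3-[(tert-butyldimethylsilyl)oxy]-2-methylpropanoic acid
Conditions: LiOH, THF/MeOH/H2O, 0 °C; then 1 M HCl to pH 4
Reagents that add atoms: lithium hydroxide [Li+].[OH-]
Why: Saponification of the methyl ester at 0 °C should give the acid without epimerisation of the α-stereocentre or β-elimination of the silyloxy group (ester hydrolysis).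

Step 12
Reactants: 14 (3R)-3-[(2Z)-4-methoxybut-2-en-2-yl]-4-methylideneoxolan-2-ol; 18 methyl 2-methylidene-4-oxopentanoate
Product: 25 (3aS,6S,7R,7aR)-6-ethenyl-7-(3-hydroxyprop-1-en-2-yl)-6-methyl-3-methylidenehexahydro-1-benzofuran-2,4-dione, via trichlorotitanium enolate 22 (not isolated), via aldol adduct 23 (not isolated), via cyclised hydroxy ester 24 (not isolated)
Conditions: 18, TiCl4 (1.1 equiv), i-Pr2NEt (1.2 equiv), CH2Cl2, −78 °C; then 14, i-Pr2NEt (1.0 equiv), −78 °C; then TiCl4 (2.0 equiv), i-Pr2NEt (1.1 equiv), −78 to −20 °C; aq. NaHCO3; then PPTS, CH2Cl2, rt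
Reagents that add atoms: none
Why: Proposed new method: the Z enolate 22 of tetravalent titanium, formed by soft enolisation of 18 at the more acidic allylic C7 methylene, should add through a closed chair transition state to the open hydroxy-aldehyde form of 14, held on titanium as a seven-membered chelate through the C15 alkoxide (23); a second enolisation towards the C9 methyl group and ionisation of the Z-allylic methyl ether by TiCl4 should then let C9 capture the tertiary end C10 of the allyl cation (24), and acid closes the lactone (25). The closest known reaction types are the titanium-enolate aldol addition, the formal (3+3) cyclisation of ketone α,α'-bis-nucleophiles (1,3-bis-silyl enol ethers) with 1,3-bis-electrophiles, and the SN1 α-alkylation of titanium or silyl enolates by tertiary and allylic cations; new is the use of one ketone twice against a lactol and an allylic ether held in one molecule. The carbocycle is closed by 6-exo attack of the exocyclic C8=C9 enolate on the cation terminus C10 through a chair, and the lactone by 5-exo-trig acyl substitution of the C6 oxygen on the C12 ester. C6 is set by attack on the aldehyde face anti to the Z-alkenyl arm that stands outside the chelate ring, C7 by the syn preference of the Z enolate in the closed transition state (trans on the ring), and C10 by the chair in which H5 eclipses the C10–C1 bond to avoid 1,3-allylic strain with C2, which puts the methyl group axial and the future vinyl group equatorial. The step needs carbon attack at C10 and not at C2 or by oxygen, which the six-membered against an eight-membered ring and the reversibility of ether formation under the ionising conditions should secure, and it needs enolisation first at C7 and then at C9, which the higher acidity of the allylic C7 methylene and its tertiary nature after the aldol addition should secure.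

Step 13
Reactants: 25 (3aS,6S,7R,7aR)-6-ethenyl-7-(3-hydroxyprop-1-en-2-yl)-6-methyl-3-methylidenehexahydro-1-benzofuran-2,4-dione
Product: 26 (3aS,6S,7R,7aR)-7-[3-[(tert-butyldimethylsilyl)oxy]prop-1-en-2-yl]-6-ethenyl-6-methyl-3-methylidenehexahydro-1-benzofuran-2,4-dione
Conditions: TBSCl, imidazole, CH2Cl2, 0 °C
Reagents that add atoms: tert-butyldimethylsilyl chloride CC(C)(C)[Si](C)(C)Cl
Why: Silylation of the only hydroxyl group (C15–OH) protects it before C8 is reduced and esterified (silyl ether formation).

Step 14
Reactants: 26 (3aS,6S,7R,7aR)-7-[3-[(tert-butyldimethylsilyl)oxy]prop-1-en-2-yl]-6-ethenyl-6-methyl-3-methylidenehexahydro-1-benzofuran-2,4-dione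
Product: 27 (3aR,4R,6S,7R,7aR)-7-[3-[(tert-butyldimethylsilyl)oxy]prop-1-en-2-yl]-6-ethenyl-4-hydroxy-6-methyl-3-methylidenehexahydro-1-benzofuran-2(3H)-one
Conditions: LiAlH(Ot-Bu)3, THF, −78 to −40 °C
Reagents that add atoms: none
Why: In this ketone reduction the axial C10 methyl group blocks the axial trajectory at C8, so the bulky hydride should attack along the equatorial trajectory on the α-face and give the axial 8β-alcohol, while lactone and enoate stay intact (diastereoselective hydride reduction).

Step 15
Reactants: 27 (3aR,4R,6S,7R,7aR)-7-[3-[(tert-butyldimethylsilyl)oxy]prop-1-en-2-yl]-6-ethenyl-4-hydroxy-6-methyl-3-methylidenehexahydro-1-benzofuran-2(3H)-one; 21 (2R)-3-[(tert-butyldimethylsilyl)oxy]-2-methylpropanoic acid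
Product: 28 (3aR,4S,6S,7R,7aR)-7-[3-[(tert-butyldimethylsilyl)oxy]prop-1-en-2-yl]-6-ethenyl-6-methyl-3-methylidene-2-oxooctahydro-1-benzofuran-4-yl (2R)-3-[(tert-butyldimethylsilyl)oxy]-2-methylpropanoate
Conditions: PPh3, DIAD, toluene, 0 °C to rt
Reagents that add atoms: none
Why: Mitsunobu esterification of the axial secondary alcohol with acid 21 proceeds with inversion at C8 and should install the equatorial 8α-acyloxy group of the target, the stereocentre of the acid not being involved.

Step 16
Reactants: 28 (3aR,4S,6S,7R,7aR)-7-[3-[(tert-butyldimethylsilyl)oxy]prop-1-en-2-yl]-6-ethenyl-6-methyl-3-methylidene-2-oxooctahydro-1-benzofuran-4-yl (2R)-3-[(tert-butyldimethylsilyl)oxy]-2-methylpropanoate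
Product: 29 (3aR,4S,6S,7R,7aR)-6-ethenyl-7-(3-hydroxyprop-1-en-2-yl)-6-methyl-3-methylidene-2-oxooctahydro-1-benzofuran-4-yl (2R)-3-hydroxy-2-methylpropanoate
Conditions: HF·pyridine, pyridine, THF, 0 °C to rt
Reagents that add atoms: none
Why: Buffered acidic fluoride should cleave both primary silyl ethers without acyl migration, β-elimination of the acyloxy groups or attack on the α-methylene lactone (desilylation).

**Compound list**

1 | but-2-yn-1-ol | CC#CCO | starting material
2 | sodium 2,2-bis(2-methoxyethoxy)-3-methyl-2,5-dihydro-1,2-oxaaluminol-2-uide (cyclic alkenylalanate) | [Na+].CC1=CCO[Al-]1(OCCOC)OCCOC | intermediate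
3 | (2Z)-3-iodobut-2-en-1-ol | OC/C=C(/C)I | intermediate
4 | (2Z)-3-iodo-1-methoxybut-2-ene | COC/C=C(/C)I | intermediate
5 | [(2E)-4-methoxybut-2-en-2-yl]lithium | COC/C=C(/C)[Li] | intermediate
6 | lithium [(2E)-4-methoxybut-2-en-2-yl]tri(propan-2-yloxy)borate | [Li+].COC/C=C(/C)[B-](OC(C)C)(OC(C)C)OC(C)C | intermediate
7 | [(2E)-4-methoxybut-2-en-2-yl]boronic acid | COC/C=C(/C)B(O)O | intermediate
8 | methyl (2E)-4,4-dimethoxybut-2-enoate | COC(=O)/C=C/C(OC)OC | starting material
9 | methyl (3S,4Z)-3-(dimethoxymethyl)-6-methoxy-4-methylhex-4-enoate | COC(=O)C[C@H](C(OC)OC)/C(C)=C\COC | intermediate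
10 | methyl (3S,4Z)-2-[(dimethylamino)methyl]-3-(dimethoxymethyl)-6-methoxy-4-methylhex-4-enoate (both C2 epimers) | COC(=O)C(CN(C)C)[C@H](C(OC)OC)/C(C)=C\COC | intermediate
11 | N-methyl quaternary ammonium iodide of 10 (trimethylammonium salt) | COC(=O)C(C[N+](C)(C)C)[C@H](C(OC)OC)/C(C)=C\COC.[I-] | intermediate
12 | methyl (3R,4Z)-3-(dimethoxymethyl)-6-methoxy-4-methyl-2-methylidenehex-4-enoate | COC(=O)C(=C)[C@H](C(OC)OC)/C(C)=C\COC | intermediate
13 | (3R,4Z)-3-(dimethoxymethyl)-6-methoxy-4-methyl-2-methylidenehex-4-en-1-ol | OCC(=C)[C@H](C(OC)OC)/C(C)=C\COC | intermediate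
14 | (3R)-3-[(2Z)-4-methoxybut-2-en-2-yl]-4-methylideneoxolan-2-ol (anomers) | OC1OCC(=C)[C@H]1/C(C)=C\COC | intermediate
15 | trimethyl phosphonoacetate | COC(=O)CP(=O)(OC)OC | starting material
16 | chloroacetone | CC(=O)CCl | starting material
17 | methyl 2-(dimethoxyphosphoryl)-4-oxopentanoate | COC(=O)C(CC(C)=O)P(=O)(OC)OC | intermediate
18 | methyl 2-methylidene-4-oxopentanoate | COC(=O)C(=C)CC(C)=O | intermediate
19 | methyl (2R)-3-hydroxy-2-methylpropanoate | COC(=O)[C@H](C)CO | starting material
20 | methyl (2R)-3-[(tert-butyldimethylsilyl)oxy]-2-methylpropanoate | COC(=O)[C@H](C)CO[Si](C)(C)C(C)(C)C | intermediate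
21 | (2R)-3-[(tert-butyldimethylsilyl)oxy]-2-methylpropanoic acid | OC(=O)[C@H](C)CO[Si](C)(C)C(C)(C)C | intermediate
22 | trichloro{[(2Z)-4-(methoxycarbonyl)penta-2,4-dien-2-yl]oxy}titanium | COC(=O)C(=C)/C=C(/C)O[Ti](Cl)(Cl)Cl | intermediate
23 | methyl (3S,4R,5R,6Z)-3-acetyl-4-hydroxy-5-(3-hydroxyprop-1-en-2-yl)-8-methoxy-6-methyl-2-methylideneoct-6-enoate (titanium-bound in the flask) | CC(=O)[C@@H](C(=C)C(=O)OC)[C@H](O)[C@@H](C(=C)CO)/C(C)=C\COC | intermediate
24 | methyl 2-[(1S,2R,3R,4S)-4-ethenyl-2-hydroxy-3-(3-hydroxyprop-1-en-2-yl)-4-methyl-6-oxocyclohexyl]prop-2-enoate | C=C[C@]1(C)CC(=O)[C@@H](C(=C)C(=O)OC)[C@H](O)[C@H]1C(=C)CO | intermediate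
25 | (3aS,6S,7R,7aR)-6-ethenyl-7-(3-hydroxyprop-1-en-2-yl)-6-methyl-3-methylidenehexahydro-1-benzofuran-2,4-dione | C=C[C@]1(C)CC(=O)[C@H]2C(=C)C(=O)O[C@@H]2[C@H]1C(=C)CO | intermediate
26 | (3aS,6S,7R,7aR)-7-[3-[(tert-butyldimethylsilyl)oxy]prop-1-en-2-yl]-6-ethenyl-6-methyl-3-methylidenehexahydro-1-benzofuran-2,4-dione | C=C[C@]1(C)CC(=O)[C@H]2C(=C)C(=O)O[C@@H]2[C@H]1C(=C)CO[Si](C)(C)C(C)(C)C | intermediate
27 | (3aR,4R,6S,7R,7aR)-7-[3-[(tert-butyldimethylsilyl)oxy]prop-1-en-2-yl]-6-ethenyl-4-hydroxy-6-methyl-3-methylidenehexahydro-1-benzofuran-2(3H)-one | C=C[C@]1(C)C[C@@H](O)[C@H]2C(=C)C(=O)O[C@@H]2[C@H]1C(=C)CO[Si](C)(C)C(C)(C)C | intermediate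
28 | (3aR,4S,6S,7R,7aR)-7-[3-[(tert-butyldimethylsilyl)oxy]prop-1-en-2-yl]-6-ethenyl-6-methyl-3-methylidene-2-oxooctahydro-1-benzofuran-4-yl (2R)-3-[(tert-butyldimethylsilyl)oxy]-2-methylpropanoate | C=C[C@]1(C)C[C@H](OC(=O)[C@H](C)CO[Si](C)(C)C(C)(C)C)[C@H]2C(=C)C(=O)O[C@@H]2[C@H]1C(=C)CO[Si](C)(C)C(C)(C)C | intermediate
29 | (3aR,4S,6S,7R,7aR)-6-ethenyl-7-(3-hydroxyprop-1-en-2-yl)-6-methyl-3-methylidene-2-oxooctahydro-1-benzofuran-4-yl (2R)-3-hydroxy-2-methylpropanoate | C=C[C@]1(C)C[C@H](OC(=O)[C@H](C)CO)[C@H]2C(=C)C(=O)O[C@@H]2[C@H]1C(=C)CO | target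

**Totals**

Total step count: 16. Longest linear sequence: 12 steps (steps 1 to 7, then 12 to 16).

**Steps most likely to fail**

1. Step 12 (proposed new method). Several processes may divert it:
 - ionisation of the titanium lactolate to the cyclic oxocarbenium ion, so that carbon–carbon bond formation keeps C6 and C15 joined through the ring oxygen;
 - β-elimination of the titanium aldolate;
 - capture of the allyl cation by the C4=C3 methylidene group before the C9 enolate exists;
 - loss of the Z geometry of the allyl cation and with it the facial control at C10.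

 Fallback (known reaction types, the two bonds made in separate steps), setting out from 14: an indium-mediated Barbier allylation with methyl 2-(bromomethyl)-4-oxopent-2-enoate (In, THF/H2O, rt; then PPTS) should give the trans acetyl α-methylene lactone F1. Silylation (Me3SiOTf, Et3N, CH2Cl2, −78 °C) should give the bis(trimethylsilyl) compound F2, with the silyl enol ether on the methyl side and a silyl ether at C15. SnCl4 (CH2Cl2, −78 °C) then ionises the allylic methyl ether for SN1 alkylation of the silyl enol ether; aqueous acid work-up closes the sequence, which comes back at 25.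

2. Step 15. The activated axial C8 oxygen may undergo anti-elimination with the axial hydrogens on C7 or C9 instead of substitution, and the aliphatic acid may react sluggishly at the hindered centre. Fallback (retentive acylation instead of invertive substitution), setting out from 26: a reversible Meerwein–Ponndorf–Verley reduction (Al(Oi-Pr)3, i-PrOH, toluene, 60 °C) under thermodynamic control should give the equatorial 8α-alcohol F3. Steglich esterification with 21 (DCC, DMAP, CH2Cl2, rt) then comes back at 28.

3. Step 4. The α-branched alkenylboronic acid may transmetalate slowly and protodeboronate, and facial discrimination on the acetal-bearing enoate may be insufficient. Fallback (auxiliary control instead of catalyst control), setting out from 8 and 4: saponification of 8 (LiOH, THF/H2O) gives (2E)-4,4-dimethoxybut-2-enoic acid F4. Its pivalic mixed anhydride acylates lithiated (4R)-4-benzyl-1,3-oxazolidin-2-one to give the N-enoyl oxazolidinone F5. Conjugate addition of the alkenylcopper reagent made from 4 (t-BuLi; CuBr·SMe2; MgBr2·OEt2, THF, −78 °C), anti to the benzyl group of the chelated imide, should give the adduct F6. Methanolysis (MeOMgBr, MeOH/CH2Cl2, 0 °C) comes back at 9.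

Further compounds
F1 | step 12 | (4S,5R)-4-acetyl-5-[(3R,4Z)-1-hydroxy-6-methoxy-4-methyl-2-methylidenehex-4-en-3-yl]-3-methylideneoxolan-2-one | CC(=O)[C@H]1C(=C)C(=O)O[C@@H]1[C@@H](C(=C)CO)/C(C)=C\COC
F2 | step 12 | (4S,5R)-5-[(3R,4Z)-6-methoxy-4-methyl-2-methylidene-1-[(trimethylsilyl)oxy]hex-4-en-3-yl]-3-methylidene-4-{1-[(trimethylsilyl)oxy]ethenyl}oxolan-2-one | C=C(O[Si](C)(C)C)[C@H]1C(=C)C(=O)O[C@@H]1[C@@H](C(=C)CO[Si](C)(C)C)/C(C)=C\COC
F3 | step 15 | (3aR,4S,6S,7R,7aR)-7-[3-[(tert-butyldimethylsilyl)oxy]prop-1-en-2-yl]-6-ethenyl-4-hydroxy-6-methyl-3-methylidenehexahydro-1-benzofuran-2(3H)-one | C=C[C@]1(C)C[C@H](O)[C@H]2C(=C)C(=O)O[C@@H]2[C@H]1C(=C)CO[Si](C)(C)C(C)(C)C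
F4 | step 4 | (2E)-4,4-dimethoxybut-2-enoic acid | COC(OC)/C=C/C(=O)O
F5 | step 4 | (4R)-4-benzyl-3-[(2E)-4,4-dimethoxybut-2-enoyl]-1,3-oxazolidin-2-one | COC(OC)/C=C/C(=O)N1[C@H](Cc2ccccc2)COC1=O
F6 | step 4 | (4R)-4-benzyl-3-[(3S,4Z)-3-(dimethoxymethyl)-6-methoxy-4-methylhex-4-enoyl]-1,3-oxazolidin-2-one | COC/C=C(/C)[C@H](CC(=O)N1[C@H](Cc2ccccc2)COC1=O)C(OC)OC
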